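**Retrosynthetic overview**
1. Target 10 ⇐ bis-tosylate 9 ⇐ lactol 8 ⇐ lactone 7: the oxolane of the target is the γ-lactone ring of 7 with C=O taken down to CH2, so the C-2–O bond is never broken.
2. 7 ⇐ lactone 5 + aldehyde 2 by an anti-aldol at the lactone α-carbon (sets C-4 and the carbinol carbon).
3. 5 ⇐ enal 3 + aldehyde 2 by a carbene-catalysed homoenolate annulation: the β-carbon of the enal, electrophilic by nature, is made nucleophilic and joined to the aldehyde carbon (C-2–C-3 bond). This step forms the only ring and sets C-2; C-3 follows by equilibration.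
4. 2 ⇐ vanillin 1 by O-sulfonylation.

Assumptions: oxolane numbering is used throughout (O-1, C-2 aryl, C-3 carboxylate or CH2OH, C-4, C-5); "tosyloxy" means 4-methylbenzenesulfonyloxy. The sense of induction of the triazolium catalyst in step 2 is not predicted here; it is fixed in a test run, and both antipodes of the precatalyst are sold.

**Step 1**
Reactants: 1 vanillin
Product: 2 4-formyl-2-methoxyphenyl 4-methylbenzenesulfonate
Conditions: TsCl (1.1 equiv), Et3N (1.5 equiv), DMAP (5 mol %), CH2Cl2, 0 °C → rt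
Reagents that add atoms: 4-methylbenzenesulfonyl chloride (TsCl), Cc1ccc(cc1)S(=O)(=O)Cl
Why: Phenol O-sulfonylation; the tosylate makes the aldehyde a better electrophile for step 2, has no enolisable hydrogen for step 3, and deactivates the benzylic positions toward the Lewis acid of step 5.

**Step 2**
Reactants: 2 4-formyl-2-methoxyphenyl 4-methylbenzenesulfonate; 3 ethyl (E)-4-oxobut-2-enoate
Product: 5 ethyl (2R,3R)-2-(3-methoxy-4-tosyloxyphenyl)-5-oxooxolane-3-carboxylate, via cis-lactone 4 (not isolated)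
Conditions: chiral N-mesityl aminoindanol-triazolium chloride (10 mol %), DBU (20 mol %), THF, 0 °C, 3 added over 6 h to 2 (1.5 equiv); then DBU (1.0 equiv), rt; recrystallise
Reagents that add atoms: none
Why: Proposed new method: the triazolylidene adds to the formyl group of 3 to give an extended Breslow intermediate that is nucleophilic at the carbon β to the former aldehyde (the one bearing CO2Et); this carbon attacks the tosylate-activated aldehyde 2 inside the chiral pocket of the aminoindanol scaffold and sets C-2 as R; tautomerisation to the acyl azolium and O-acylation close the lactone and release the carbene; the kinetic cis-lactone 4 is then epimerised by DBU at the ester-bearing C-3 to the more stable 2,3-trans isomer 5 without touching C-2 (ring-opening elimination would be a retro-5-endo-trig process and is slow); the closest known reaction type is the NHC-catalysed homoenolate annulation of enals with aromatic aldehydes to γ-butyrolactones (1,3-dimesitylimidazolylidene/DBU), together with chiral-triazolium homoenolate chemistry of 4-oxoenoates under strong-base conditions.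

**Step 3**
Reactants: 5 ethyl (2R,3R)-2-(3-methoxy-4-tosyloxyphenyl)-5-oxooxolane-3-carboxylate; 2 4-formyl-2-methoxyphenyl 4-methylbenzenesulfonate (second equivalent)
Product: 7 ethyl (2R,3R,4S)-4-[(R)-hydroxy(3-methoxy-4-tosyloxyphenyl)methyl]-2-(3-methoxy-4-tosyloxyphenyl)-5-oxooxolane-3-carboxylate, via boron enolate 6 (not isolated)
Conditions: (c-C6H11)2BOTf (1.5 equiv), Et3N (2 equiv), CH2Cl2, −78 °C; 2 (1.2 equiv), −78 → −40 °C; pH 7 buffer, MeOH, H2O2, 0 °C
Reagents that add atoms: none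
Why: Abiko–Masamune-type anti-selective boron aldol: soft enolisation of the more acidic, unhindered lactone α-CH2 gives the ring-locked E(O)-enolate, which adds to 2 through a closed chair transition state (anti aldol, R carbinol) on the face opposite the C-3 ester (3,4-trans, C-4 S).

**Step 4**
Reactants: 7 ethyl (2R,3R,4S)-4-[(R)-hydroxy(3-methoxy-4-tosyloxyphenyl)methyl]-2-(3-methoxy-4-tosyloxyphenyl)-5-oxooxolane-3-carboxylate
Product: 8 (3S,4S,5R)-3-[(R)-hydroxy(3-methoxy-4-tosyloxyphenyl)methyl]-4-(hydroxymethyl)-5-(3-methoxy-4-tosyloxyphenyl)oxolan-2-ol (anomer mixture)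
Conditions: iBu2AlH (5 equiv), CH2Cl2, −78 → −40 °C; aq. KNaC4H4O6
Reagents that add atoms: none
Why: iBu2AlH half-reduction of a γ-lactone: the aluminium lactolate is stable at low temperature while the ethyl ester is taken on to the primary alcohol; aryl tosylates are inert under these conditions, and the new lactol centre is an anomer mixture that disappears in step 5.

**Step 5**
Reactants: 8 (3S,4S,5R)-3-[(R)-hydroxy(3-methoxy-4-tosyloxyphenyl)methyl]-4-(hydroxymethyl)-5-(3-methoxy-4-tosyloxyphenyl)oxolan-2-ol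
Product: 9 4-[(2R,3S,4R)-4-[(R)-hydroxy(3-methoxy-4-tosyloxyphenyl)methyl]-3-(hydroxymethyl)oxolan-2-yl]-2-methoxyphenyl 4-methylbenzenesulfonate
Conditions: Et3SiH (4 equiv), BF3·OEt2 (2 equiv, promoter), CH2Cl2, −78 → −30 °C; aq. NaHCO3
Reagents that add atoms: none
Why: Ionic hydrogenation of the lactol through the cyclic oxocarbenium ion; the sulfonylated aryl rings make both benzylic C–O bonds too poor to ionise at low temperature, so C-2 and the carbinol centre are untouched and no new stereocentre is formed.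

**Step 6**
Reactants: 9 4-[(2R,3S,4R)-4-[(R)-hydroxy(3-methoxy-4-tosyloxyphenyl)methyl]-3-(hydroxymethyl)oxolan-2-yl]-2-methoxyphenyl 4-methylbenzenesulfonate
Product: 10 4-[(2R,3S,4R)-4-[(R)-hydroxy(4-hydroxy-3-methoxyphenyl)methyl]-3-(hydroxymethyl)oxolan-2-yl]-2-methoxyphenol (target)
Conditions: KOH (6 equiv), MeOH/H2O 4:1, 60 °C; aq. NH4Cl to pH 6
Reagents that add atoms: none
Why: Aryl sulfonate cleavage by nucleophilic attack at sulfur (S–O scission), which leaves the phenol oxygen and all four stereocentres untouched; the molecule has no carbonyl group left, so no retro-aldol path is open.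

**Compound list**
1 | vanillin (4-hydroxy-3-methoxybenzaldehyde) | COc1cc(C=O)ccc1O | starting material
2 | 4-formyl-2-methoxyphenyl 4-methylbenzenesulfonate | COc1cc(C=O)ccc1OS(=O)(=O)c1ccc(C)cc1 | intermediate
3 | ethyl (E)-4-oxobut-2-enoate | CCOC(=O)/C=C/C=O | starting material
4 | ethyl (2R,3S)-2-(3-methoxy-4-tosyloxyphenyl)-5-oxooxolane-3-carboxylate (cis-lactone) | CCOC(=O)[C@H]1CC(=O)O[C@H]1c1ccc(OS(=O)(=O)c2ccc(C)cc2)c(OC)c1 | intermediate (not isolated)
5 | ethyl (2R,3R)-2-(3-methoxy-4-tosyloxyphenyl)-5-oxooxolane-3-carboxylate (trans-lactone) | CCOC(=O)[C@@H]1CC(=O)O[C@H]1c1ccc(OS(=O)(=O)c2ccc(C)cc2)c(OC)c1 | intermediate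
6 | dicyclohexylboron enolate of 5 (ethyl (4R,5R)-2-(dicyclohexylboryloxy)-5-(3-methoxy-4-tosyloxyphenyl)-4,5-dihydrofuran-4-carboxylate) | CCOC(=O)[C@@H]1C=C(OB(C2CCCCC2)C2CCCCC2)O[C@H]1c1ccc(OS(=O)(=O)c2ccc(C)cc2)c(OC)c1 | intermediate (not isolated)
7 | ethyl (2R,3R,4S)-4-[(R)-hydroxy(3-methoxy-4-tosyloxyphenyl)methyl]-2-(3-methoxy-4-tosyloxyphenyl)-5-oxooxolane-3-carboxylate | O[C@@H](c1ccc(OS(=O)(=O)c2ccc(C)cc2)c(OC)c1)[C@H]1C(=O)O[C@@H](c2ccc(OS(=O)(=O)c3ccc(C)cc3)c(OC)c2)[C@@H]1C(=O)OCC | intermediate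
8 | (3S,4S,5R)-3-[(R)-hydroxy(3-methoxy-4-tosyloxyphenyl)methyl]-4-(hydroxymethyl)-5-(3-methoxy-4-tosyloxyphenyl)oxolan-2-ol (anomer mixture) | O[C@@H](c1ccc(OS(=O)(=O)c2ccc(C)cc2)c(OC)c1)[C@H]1C(O)O[C@@H](c2ccc(OS(=O)(=O)c3ccc(C)cc3)c(OC)c2)[C@@H]1CO | intermediate
9 | 4-[(2R,3S,4R)-4-[(R)-hydroxy(3-methoxy-4-tosyloxyphenyl)methyl]-3-(hydroxymethyl)oxolan-2-yl]-2-methoxyphenyl 4-methylbenzenesulfonate | O[C@@H](c1ccc(OS(=O)(=O)c2ccc(C)cc2)c(OC)c1)[C@H]1CO[C@@H](c2ccc(OS(=O)(=O)c3ccc(C)cc3)c(OC)c2)[C@@H]1CO | intermediate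
10 | 4-[(2R,3S,4R)-4-[(R)-hydroxy(4-hydroxy-3-methoxyphenyl)methyl]-3-(hydroxymethyl)oxolan-2-yl]-2-methoxyphenol | COc1cc([C@H](O)[C@H]2CO[C@@H](c3ccc(O)c(OC)c3)[C@@H]2CO)ccc1O | target

**Totals**
Total step count: 6. Longest linear sequence: 6 (1 → 2 → 5 → 7 → 8 → 9 → 10; aldehyde 2 enters twice).

**Three steps most likely to fail**

Step 2 (enantioselectivity of the annulation, and self-annulation of enal 3). The fallback sets out from 2 and 3 and comes back at 5. The annulation is run with achiral 1,3-dimesitylimidazolium chloride (10 mol %) and DBU in THF, the established enal–aldehyde lactone annulation, followed by DBU equilibration to the racemic trans-lactone. This racemate is 5 together with its enantiomer, ethyl (2S,3S)-2-(3-methoxy-4-tosyloxyphenyl)-5-oxooxolane-3-carboxylate F1. A kinetic resolution with a screened esterase (pig liver esterase or a lipase, pH 7 buffer/acetone) then hydrolyses F1 to (2S,3S)-2-(3-methoxy-4-tosyloxyphenyl)-5-oxooxolane-3-carboxylic acid F2, which is removed by an aqueous NaHCO3 wash and leaves 5. If the enzyme prefers 5 instead, the acid is kept and re-esterified with EtOH.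

Step 3 (anti/syn ratio at the carbinol carbon, and competing enolisation at the ester-bearing C-3). The fallback sets out from 5 and comes back at 7, and sets the carbinol centre by ketone reduction instead of by the aldol transition state. A lithium aldol of 5 (LiN(SiMe3)2, THF, −78 °C, then 2) is accepted as a mixture of 7 and its carbinol epimer, ethyl (2R,3R,4S)-4-[(S)-hydroxy(3-methoxy-4-tosyloxyphenyl)methyl]-2-(3-methoxy-4-tosyloxyphenyl)-5-oxooxolane-3-carboxylate F3. The mixture is oxidised with Dess–Martin periodinane to the β-keto lactone, ethyl (2R,3R,4S)-4-(3-methoxy-4-tosyloxybenzoyl)-2-(3-methoxy-4-tosyloxyphenyl)-5-oxooxolane-3-carboxylate F4, whose C-4 stays trans by equilibration. Catalyst-controlled transfer hydrogenation (RuCl(p-cymene)[(R,R)-TsDPEN], HCO2H/Et3N, rt; antipode chosen by analogy with acetophenone) then gives the R carbinol 7.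

Step 4 (lactone must stop at the lactol while the ethyl ester goes to the alcohol). The fallback sets out from 5 and comes back at 8, and differentiates the two carbonyl groups before the aldol. The ester of 5 is hydrolysed (HCl 6 M, 1,4-dioxane, 70 °C) to (2R,3R)-2-(3-methoxy-4-tosyloxyphenyl)-5-oxooxolane-3-carboxylic acid F5. The acid alone is reduced with BH3·SMe2 (THF, 0 °C) to (4S,5R)-4-(hydroxymethyl)-5-(3-methoxy-4-tosyloxyphenyl)oxolan-2-one F6. Acylation with pivaloyl chloride/pyridine gives [(2R,3S)-2-(3-methoxy-4-tosyloxyphenyl)-5-oxooxolan-3-yl]methyl 2,2-dimethylpropanoate F7. The boron aldol of step 3 with 2 gives [(2R,3S,4S)-4-[(R)-hydroxy(3-methoxy-4-tosyloxyphenyl)methyl]-2-(3-methoxy-4-tosyloxyphenyl)-5-oxooxolan-3-yl]methyl 2,2-dimethylpropanoate F8. Finally iBu2AlH (excess, CH2Cl2, −78 °C) reduces the only remaining lactone to the lactol and cleaves the pivalate, giving 8.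

**Further compounds**
F1 | step 2 | ethyl (2S,3S)-2-(3-methoxy-4-tosyloxyphenyl)-5-oxooxolane-3-carboxylate | CCOC(=O)[C@H]1CC(=O)O[C@@H]1c1ccc(OS(=O)(=O)c2ccc(C)cc2)c(OC)c1
F2 | step 2 | (2S,3S)-2-(3-methoxy-4-tosyloxyphenyl)-5-oxooxolane-3-carboxylic acid | OC(=O)[C@H]1CC(=O)O[C@@H]1c1ccc(OS(=O)(=O)c2ccc(C)cc2)c(OC)c1
F3 | step 3 | ethyl (2R,3R,4S)-4-[(S)-hydroxy(3-methoxy-4-tosyloxyphenyl)methyl]-2-(3-methoxy-4-tosyloxyphenyl)-5-oxooxolane-3-carboxylate | O[C@H](c1ccc(OS(=O)(=O)c2ccc(C)cc2)c(OC)c1)[C@H]1C(=O)O[C@@H](c2ccc(OS(=O)(=O)c3ccc(C)cc3)c(OC)c2)[C@@H]1C(=O)OCC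
F4 | step 3 | ethyl (2R,3R,4S)-4-(3-methoxy-4-tosyloxybenzoyl)-2-(3-methoxy-4-tosyloxyphenyl)-5-oxooxolane-3-carboxylate | O=C(c1ccc(OS(=O)(=O)c2ccc(C)cc2)c(OC)c1)[C@H]1C(=O)O[C@@H](c2ccc(OS(=O)(=O)c3ccc(C)cc3)c(OC)c2)[C@@H]1C(=O)OCC
F5 | step 4 | (2R,3R)-2-(3-methoxy-4-tosyloxyphenyl)-5-oxooxolane-3-carboxylic acid | OC(=O)[C@@H]1CC(=O)O[C@H]1c1ccc(OS(=O)(=O)c2ccc(C)cc2)c(OC)c1
F6 | step 4 | (4S,5R)-4-(hydroxymethyl)-5-(3-methoxy-4-tosyloxyphenyl)oxolan-2-one | OC[C@@H]1CC(=O)O[C@H]1c1ccc(OS(=O)(=O)c2ccc(C)cc2)c(OC)c1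
F7 | step 4 | [(2R,3S)-2-(3-methoxy-4-tosyloxyphenyl)-5-oxooxolan-3-yl]methyl 2,2-dimethylpropanoate | CC(C)(C)C(=O)OC[C@@H]1CC(=O)O[C@H]1c1ccc(OS(=O)(=O)c2ccc(C)cc2)c(OC)c1
F8 | step 4 | [(2R,3S,4S)-4-[(R)-hydroxy(3-methoxy-4-tosyloxyphenyl)methyl]-2-(3-methoxy-4-tosyloxyphenyl)-5-oxooxolan-3-yl]methyl 2,2-dimethylpropanoate | O[C@@H](c1ccc(OS(=O)(=O)c2ccc(C)cc2)c(OC)c1)[C@H]1C(=O)O[C@@H](c2ccc(OS(=O)(=O)c3ccc(C)cc3)c(OC)c2)[C@@H]1COC(=O)C(C)(C)C
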